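**Assumption:** the SMILES fixes C1 (R) and C3 (S) but gives no descriptor for the C7–C8' biaryl axis, so the route sets the two stereocentres and leaves the axis as it forms; if rotation is slow, the two atropo-diastereomers would be separated at the end.

Numbering used throughout: isoquinoline atoms C1–C8a; naphthalene atoms C1'–C8a' (2'-CH3, 4'-OMe, 5'-OMe, biaryl bond at C8').

## The problem

The target is a 7,8'-linked naphthylisoquinoline: a cis-1,3-dimethyl-N-methyl tetrahydroisoquinoline whose C7 is bonded to C8' of a 4',5'-dimethoxy-2'-methylnaphthalene. The hardest bond is C7–C8'. C7 lies between the O6 and O8 methoxy groups and C8' is an α-naphthyl carbon next to the peri C1'–H, so the biaryl carries three ortho substituents. Both carbons are innately nucleophilic (C7 between two donors, C8' para to the 5'-OMe), so a direct union joins two carbons of like polarity. Neither site is the one that electrophiles choose: substitution of the isoquinoline ring is expected at C5, and in the naphthalene C1' and C8' are both para to a methoxy group. The naphthalene itself, with its unsymmetrical 2'-methyl-4',5'-dimethoxy pattern, corresponds to no simple building block. Of the two stereocentres, C3 (S) can come from the chiral pool and can control C1 (R, cis) during hydride addition to a C1=N bond. The tertiary benzylic amine and the electron-rich arenes rule out late O-alkylation (quaternisation at nitrogen) and late oxidation. Two features make the key step possible. C7–H is the only ring hydrogen flanked by two methoxy oxygens (O6 and O8), so it can be removed selectively by a base. C8' stands para to O5' within the methyl-free ring C5'–C8', so that ring is a disguised 1,4-naphthoquinone monoketal with C8' as the carbonyl carbon and C5' as the ketal carbon.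

## Retrosynthesis

**19 ⇒ 18.** No skeletal bond is cut. An OH is put back on C8' and a second OMe on C5', which turns the ring C5'–C8' of target 19 into the quinol ketal 18. This makes C8' a carbinol carbon and prepares the next cut as a carbonyl addition. The forward reaction must deliver one hydride and expel water and methanol. Both C8' epimers of 18 give the same arene, and the 5'-OMe comes from the ketal, so no O-methylation is needed once the amine is present.

**18 ⇒ 10 + 16.** The C7–C8' bond is cut as the addition of an aryl anion to a ketone: aryllithium 17, made from tetrahydroisoquinoline 10 by deprotonation at C7, and quinone monoketal 16. Against a cross-coupling cut of the same bond this needs no halogen or boron at C7 and forms the crowded bond at a carbonyl carbon that becomes sp3. Fragments 10 and 16 are each about half the size of 18 and carry all the oxygen and stereochemical information. The forward step requires lithiation at C7 only and 1,2-addition to the single carbonyl of 16.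

**16 ⇒ 15 ⇒ 11 + 12.** The ketal carbon of 16 is traced to the para-methoxy carbon of naphthol 15 by an oxidative dearomatisation, which fixes the position of the carbonyl through the naphthol oxygen. Naphthol 15 is then cut at C8'–C8a' and C5'–C4a' into aryne 13 (from bromoarene 11) and 2-methoxyfuran 12, by way of the bicyclic ketal 14. This builds the whole naphthalene from two commercial monocycles, and the polarity of the cycloaddition places the furan-derived OMe peri to the aryne OMe, which is the 4',5' pattern.

**10 ⇒ 8 ⇒ 7 ⇒ 5 ⇒ 1 + 2.** In 10 the N–CH3 and C1–H bonds are cut back to dihydroisoquinoline 8 (through iminium 9), so that C3 sets C1. The C1–C8a bond of 8 is cut by a Bischler–Napieralski transform to acetamide 7; the 3,5-dimethoxyphenyl ring is symmetric, so there is no regiochemical question. Acetamide 7 comes from carbamate 5, whose C4–C4a bond is cut into aryl bromide 1 and the alaninol-derived cyclic sulfamidate 2, which carries C3 as S.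

## Roads not taken

**Alternative 1:** cut C7–C8' as a Suzuki–Miyaura coupling of the 7-boronate A1 with the 8'-bromonaphthalene A2 (the route most chemists would draw first). A1 is a 2,6-dimethoxyarylboronate, a class prone to protodeboronation, and it must itself be made by C7 lithiation, so the boron adds a step and a liability. A2 needs a bromine at C8', which direct bromination of the naphthalene would not place cleanly because C1' is equally activated. The coupling then has to form a tri-ortho-substituted biaryl at palladium. The chosen plan uses the aryllithium as it is and defines C8' by the naphthol oxygen.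

**Alternative 2:** cut C7–C8' as a biomimetic oxidative phenol coupling of the isoquinoline-6,8-diol A3 with the naphthol A4 to give the triphenol A5, followed by triple O-methylation. Both partners have several positions ortho or para to a free OH (C5 and C7 in A3; the ortho and para carbons in A4), so cross- and homo-coupled regioisomers are expected. The amine is exposed to an oxidant, and the closing O-methylation of A5 competes with quaternisation at nitrogen. The chosen plan keeps the same innate para-oxygen logic at C8' but with full site control.

**Alternative 3:** cut C8'–C8a' and C5'–C4a' instead, building the naphthalene onto a pre-formed 7-(furan-2-yl)isoquinoline A6 by Diels–Alder reaction with aryne 13 to give the oxabicycle A7, then acid opening and O-methylation. The nucleophilic end of the furan in A6 is its unsubstituted C5, which would bond to the aryne carbon remote from OMe and put the aryl-bearing bridgehead next to the 4'-OMe, the wrong orientation; sterics oppose this, so a mixture is expected. A6 still requires an aryl–furan coupling at C7, and the sequence again ends with a phenol methylation beside the amine. In the chosen plan the same aryne cycloaddition is used with 12, where electronics give the needed orientation.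

Key step: step 7

## Route

Step 1
Reactants: 1 1-bromo-3,5-dimethoxybenzene; 2 tert-butyl (4S)-4-methyl-1,2,3-oxathiazolidine-3-carboxylate 2,2-dioxide
Product: 5 tert-butyl (S)-[1-(3,5-dimethoxyphenyl)propan-2-yl]carbamate, via arylmagnesium bromide 3 (not isolated), via N-sulfamate salt 4 (not isolated)
Conditions: Mg, THF, reflux; then 2, CuI (10 mol %), THF, −20 °C → rt; then 10 % aq. citric acid, rt
Reagents that add atoms: none
Why: Grignard formation, then CuI-catalysed SN2 opening of the cyclic sulfamidate at its O-bearing CH2, the established route from amino alcohols to 1-arylpropan-2-amines. The stereocentre of 2 is not a reacting centre, so 5 keeps the S configuration of the future C3; mild aqueous acid cleaves the N-sulfate and leaves the Boc group.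

Step 2
Reactants: 5 tert-butyl (S)-[1-(3,5-dimethoxyphenyl)propan-2-yl]carbamate
Product: 7 N-[(S)-1-(3,5-dimethoxyphenyl)propan-2-yl]acetamide, via ammonium chloride 6 (not isolated)
Conditions: HCl (4 M in dioxane), rt; evaporate; then Ac2O, Et3N, CH2Cl2, 0 °C → rt
Reagents that add atoms: acetic anhydride, CC(=O)OC(C)=O
Why: Acidolysis of the Boc group, then N-acetylation of the amine; the acetyl group supplies C1 and its methyl group, and the stereocentre is not involved.

Step 3
Reactants: 7 N-[(S)-1-(3,5-dimethoxyphenyl)propan-2-yl]acetamide
Product: 8 (S)-6,8-dimethoxy-1,3-dimethyl-3,4-dihydroisoquinoline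
Conditions: POCl3, MeCN, reflux; aq. NaOH work-up
Reagents that add atoms: none
Why: Bischler–Napieralski cyclodehydration; the activated amide carbon is attacked by the arene ortho to one OMe and para to the other, and the two ortho positions of the 3,5-dimethoxyphenyl ring are equivalent, so only one dihydroisoquinoline can form. C3 is untouched.

Step 4
Reactants: 8 (S)-6,8-dimethoxy-1,3-dimethyl-3,4-dihydroisoquinoline
Product: 10 (1R,3S)-6,8-dimethoxy-1,2,3-trimethyl-1,2,3,4-tetrahydroisoquinoline, via iminium iodide 9 (not isolated)
Conditions: MeI, acetone, rt; evaporate; then NaBH4, MeOH, −78 °C → 0 °C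
Reagents that add atoms: iodomethane, CI
Why: N-Methylation of the imine gives iminium 9. Substrate-controlled borohydride reduction should deliver hydride to C1 on the face opposite the pseudoaxial 3-methyl group (which turns away from the N-methyl group), so 1-CH3 and 3-CH3 end cis, that is 1R from 3S; this is the standard entry to cis-1,3-dimethyl tetrahydroisoquinolines.

Step 5
Reactants: 11 1-bromo-3-methoxy-5-methylbenzene; 12 2-methoxyfuran
Product: 15 4,5-dimethoxy-7-methylnaphthalen-1-ol, via aryne 13 (not isolated), via oxabicyclic ketal 14 (not isolated)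
Conditions: LiN(iPr)2, 12 (3 equiv), THF, −78 °C → rt; then 1 M aq. HCl, rt (argon; product used promptly)
Reagents that add atoms: none
Why: Deprotonation of 11 between Br and OMe and loss of LiBr give aryne 13, which undergoes a polar, asynchronous aryne Diels–Alder reaction: the nucleophilic C5 of 12 bonds to the aryne carbon remote from OMe (the carbon nucleophiles attack in 3-alkoxybenzynes), so the ketal bridgehead ends peri to the aryl OMe, the head-to-head orientation known for 3-alkoxybenzynes with 2-alkoxyfurans. Acid opens 14 at the ketal carbon and tautomerisation gives the 4-methoxy-1-naphthol with OH on the future C8' and OMe on the future C5'.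

Step 6
Reactants: 15 4,5-dimethoxy-7-methylnaphthalen-1-ol
Product: 16 4,4,5-trimethoxy-7-methylnaphthalen-1(4H)-one
Conditions: PhI(OAc)2, MeOH, 0 °C
Reagents that add atoms: methanol, CO
Why: Oxidative dearomatisation of a para-methoxyphenol; the oxidised naphthol is trapped by methanol at the carbon para to the oxygen, which already bears OMe, so the quinone monoketal forms regiospecifically with the carbonyl at the future C8'.

Step 7
Reactants: 10 (1R,3S)-6,8-dimethoxy-1,2,3-trimethyl-1,2,3,4-tetrahydroisoquinoline; 16 4,4,5-trimethoxy-7-methylnaphthalen-1(4H)-one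
Product: 18 (1R,3S)-7-(1-hydroxy-4,4,5-trimethoxy-7-methyl-1,4-dihydronaphthalen-1-yl)-6,8-dimethoxy-1,2,3-trimethyl-1,2,3,4-tetrahydroisoquinoline (both epimers at the carbinol carbon), via aryllithium 17 (not isolated)
Conditions: n-BuLi, TMEDA, THF, 0 °C → rt; then 16, THF, −78 °C → −20 °C; H2O (crude 18 taken on)
Reagents that add atoms: none
Why: n-BuLi deprotonates 10 at C7, the only ring carbon flanked by two methoxy oxygens (O6 and O8), by cooperative directed ortho-metalation to give 17; C5–H has one directing oxygen, and the benzylic C1–H and C4–H2 are not activated toward an alkyllithium. Aryllithium 17 then adds 1,2 to the carbonyl of 16, the known mode for organolithiums with quinone monoketals; the closest precedent is the addition of ortho-substituted aryllithiums to benzoquinone and naphthoquinone monoketals as a biaryl synthesis. No ring is closed. The only new stereocentre is the carbinol carbon (future C8'); nothing controls it and nothing needs to, because both epimers lose it in step 8. Site selectivity rests on 16 itself: it has one carbonyl and no enolisable hydrogen, and its enone β-carbon sits next to the fully substituted ketal carbon, which disfavours conjugate addition. The new bond is made at a carbonyl carbon that becomes sp3, so the three ortho substituents of the eventual biaryl (O6, O8 and the peri C1'–H ring) do not crowd a planar coupling transition state. The ketal carbon, peri to the 4'-OMe, is untouched and carries the future 5'-OMe.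

Step 8
Reactants: 18 (1R,3S)-7-(1-hydroxy-4,4,5-trimethoxy-7-methyl-1,4-dihydronaphthalen-1-yl)-6,8-dimethoxy-1,2,3-trimethyl-1,2,3,4-tetrahydroisoquinoline
Product: 19 Ancistrobrevine A, (1R,3S)-7-(4,5-dimethoxy-7-methylnaphthalen-1-yl)-6,8-dimethoxy-1,2,3-trimethyl-1,2,3,4-tetrahydroisoquinoline
Conditions: Et3SiH (1.5 equiv), CF3CO2H, CH2Cl2, −40 °C → 0 °C; aq. NaHCO3
Reagents that add atoms: none
Why: Reductive aromatisation of a quinol ketal by ionic hydrogenation: acid ionises the ketal (or the tertiary alcohol) to a delocalised cation, Et3SiH delivers one hydride, and the resulting dihydronaphthalene loses the remaining leaving group (water or methanol) to give the naphthalene. Every order of these events leads to the same arene, both carbinol epimers converge, and the 5'-OMe is retained from the ketal; C1 and C3 are not affected, and the biaryl axis forms here.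

## Compound list

1 | 1-bromo-3,5-dimethoxybenzene | COc1cc(Br)cc(OC)c1 | starting material
2 | tert-butyl (4S)-4-methyl-1,2,3-oxathiazolidine-3-carboxylate 2,2-dioxide | C[C@H]1COS(=O)(=O)N1C(=O)OC(C)(C)C | starting material
3 | (3,5-dimethoxyphenyl)magnesium bromide | COc1cc([Mg]Br)cc(OC)c1 | intermediate
4 | bromomagnesium (S)-N-(tert-butoxycarbonyl)-N-[1-(3,5-dimethoxyphenyl)propan-2-yl]sulfamate | COc1cc(C[C@H](C)N(C(=O)OC(C)(C)C)S(=O)(=O)O[Mg]Br)cc(OC)c1 | intermediate
5 | tert-butyl (S)-[1-(3,5-dimethoxyphenyl)propan-2-yl]carbamate | COc1cc(C[C@H](C)NC(=O)OC(C)(C)C)cc(OC)c1 | intermediate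
6 | (S)-1-(3,5-dimethoxyphenyl)propan-2-aminium chloride | COc1cc(C[C@H](C)[NH3+])cc(OC)c1.[Cl-] | intermediate
7 | N-[(S)-1-(3,5-dimethoxyphenyl)propan-2-yl]acetamide | COc1cc(C[C@H](C)NC(C)=O)cc(OC)c1 | intermediate
8 | (S)-6,8-dimethoxy-1,3-dimethyl-3,4-dihydroisoquinoline | COc1cc2c(c(OC)c1)C(C)=N[C@@H](C)C2 | intermediate
9 | (S)-6,8-dimethoxy-1,2,3-trimethyl-3,4-dihydroisoquinolin-2-ium iodide | COc1cc2c(c(OC)c1)C(C)=[N+](C)[C@@H](C)C2.[I-] | intermediate
10 | (1R,3S)-6,8-dimethoxy-1,2,3-trimethyl-1,2,3,4-tetrahydroisoquinoline | COc1cc2c(c(OC)c1)[C@@H](C)N(C)[C@@H](C)C2 | intermediate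
11 | 1-bromo-3-methoxy-5-methylbenzene | COc1cc(C)cc(Br)c1 | starting material
12 | 2-methoxyfuran | COc1ccco1 | starting material
13 | 3-methoxy-5-methylbenzyne | COC1=CC(C)=CC#C1 | intermediate
14 | 4,5-dimethoxy-7-methyl-1,4-dihydro-1,4-epoxynaphthalene (racemic) | COC12OC(C=C1)c1cc(C)cc(OC)c12 | intermediate
15 | 4,5-dimethoxy-7-methylnaphthalen-1-ol | COc1ccc(O)c2cc(C)cc(OC)c12 | intermediate
16 | 4,4,5-trimethoxy-7-methylnaphthalen-1(4H)-one | COc1cc(C)cc2c1C(OC)(OC)C=CC2=O | intermediate
17 | [(1R,3S)-6,8-dimethoxy-1,2,3-trimethyl-1,2,3,4-tetrahydroisoquinolin-7-yl]lithium | COc1cc2c(c(OC)c1[Li])[C@@H](C)N(C)[C@@H](C)C2 | intermediate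
18 | (1R,3S)-7-(1-hydroxy-4,4,5-trimethoxy-7-methyl-1,4-dihydronaphthalen-1-yl)-6,8-dimethoxy-1,2,3-trimethyl-1,2,3,4-tetrahydroisoquinoline (both carbinol epimers) | COc1cc2c(c(OC)c1C1(O)C=CC(OC)(OC)c3c(OC)cc(C)cc13)[C@@H](C)N(C)[C@@H](C)C2 | intermediate
19 | Ancistrobrevine A | COc1cc2c(c(OC)c1-c1ccc(OC)c3c(OC)cc(C)cc13)[C@@H](C)N(C)[C@@H](C)C2 | target

## Step count and risk

Total: 8 steps. Longest linear sequence: 6 steps (1, 2, 3, 4, 7, 8); the naphthalene branch (5, 6) joins at step 7.

**Step 7 (key step).** The most likely failure is electron transfer from the electron-rich aryllithium to the dienone, which would return 10 and 15 after work-up in place of the adduct. Incomplete lithiation at C7 is the second concern. Fallback (sets out from 10 and 15, rejoins at 19): naphthol 15 would be converted with Tf2O and pyridine into 4,5-dimethoxy-7-methylnaphthalen-1-yl trifluoromethanesulfonate F1. Aryllithium 17 would be transmetalated with ZnCl2 to the arylzinc chloride F2, and the two would be joined by a Negishi coupling (Pd(OAc)2, 2-dicyclohexylphosphino-2',6'-dimethoxybiphenyl, THF, 60 °C) to give 19 directly. This forms the same bond by cross-coupling and avoids an arylboron species.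

**Step 8.** A second hydride transfer could compete with aromatisation and remove the C5' oxygen. Adventitious water could hydrolyse the ketal before reduction, and the cation could undergo aryl migration. Fallback (from 18, rejoins at 19): 18 would be hydrolysed deliberately (aq. AcOH, THF, 0 °C) to the quinol 4-aryl-4-hydroxy-8-methoxy-6-methylnaphthalen-1(4H)-one F3. F3 would be reduced by electron transfer (Zn, AcOH) to the naphthol F4, and the phenol would be methylated with Me3SiCHN2 in MeOH/toluene, which does not alkylate the tertiary amine, to give 19.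

**Step 5.** The aryne may be captured by diisopropylamide or by ring-metalated 12 instead of undergoing cycloaddition, or the cycloaddition may proceed in the head-to-tail sense. Fallback (aryne-free; sets out from 10 as 17, rejoins at 19): methyl 3-methylbut-2-enoate would be converted (LiN(iPr)2, Me3SiCl) into 1-methoxy-3-methyl-1-(trimethylsilyloxy)buta-1,3-diene F5. Diels–Alder reaction of F5 with excess p-benzoquinone, with loss of methanol and oxidation, would give 5-hydroxy-7-methylnaphthalene-1,4-dione F6. Methylation (MeI, Ag2O) would give 5-methoxy-7-methylnaphthalene-1,4-dione F7. In F7 the C4 carbonyl is a vinylogous ester shielded by the peri OMe, so 17 should add at C1 to give the quinol F3, which would be carried to 19 through the naphthol F4 as described for step 8.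

**Step 4.** Hydride addition to the N-methyl iminium ion may show poor facial selectivity, and N-alkylation of the hindered imine may be slow. Fallback (from 8, rejoins at 10): the neutral imine 8 would be reduced first (NaBH4, MeOH, −78 °C), the well-established cis-selective case, to (1R,3S)-6,8-dimethoxy-1,3-dimethyl-1,2,3,4-tetrahydroisoquinoline F8. The secondary amine would then be methylated reductively (aq. CH2O, NaBH(OAc)3) to give 10.

## Further compounds

F1 | step 7 | 4,5-dimethoxy-7-methylnaphthalen-1-yl trifluoromethanesulfonate | COc1ccc(OS(=O)(=O)C(F)(F)F)c2cc(C)cc(OC)c12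
F2 | step 7 | chloro[(1R,3S)-6,8-dimethoxy-1,2,3-trimethyl-1,2,3,4-tetrahydroisoquinolin-7-yl]zinc | COc1cc2c(c(OC)c1[Zn]Cl)[C@@H](C)N(C)[C@@H](C)C2
F3 | step 8 | 4-[(1R,3S)-6,8-dimethoxy-1,2,3-trimethyl-1,2,3,4-tetrahydroisoquinolin-7-yl]-4-hydroxy-8-methoxy-6-methylnaphthalen-1(4H)-one (both carbinol epimers) | COc1cc2c(c(OC)c1C1(O)C=CC(=O)c3c(OC)cc(C)cc13)[C@@H](C)N(C)[C@@H](C)C2
F4 | step 8 | 4-[(1R,3S)-6,8-dimethoxy-1,2,3-trimethyl-1,2,3,4-tetrahydroisoquinolin-7-yl]-8-methoxy-6-methylnaphthalen-1-ol | COc1cc2c(c(OC)c1-c1ccc(O)c3c(OC)cc(C)cc13)[C@@H](C)N(C)[C@@H](C)C2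
F5 | step 5 | 1-methoxy-3-methyl-1-(trimethylsilyloxy)buta-1,3-diene | COC(O[Si](C)(C)C)=CC(C)=C
F6 | step 5 | 5-hydroxy-7-methylnaphthalene-1,4-dione | Cc1cc(O)c2C(=O)C=CC(=O)c2c1
F7 | step 5 | 5-methoxy-7-methylnaphthalene-1,4-dione | COc1cc(C)cc2C(=O)C=CC(=O)c12
F8 | step 4 | (1R,3S)-6,8-dimethoxy-1,3-dimethyl-1,2,3,4-tetrahydroisoquinoline | COc1cc2c(c(OC)c1)[C@@H](C)N[C@@H](C)C2
A1 | alternative 1 | (1R,3S)-6,8-dimethoxy-1,2,3-trimethyl-7-(4,4,5,5-tetramethyl-1,3,2-dioxaborolan-2-yl)-1,2,3,4-tetrahydroisoquinoline | COc1cc2c(c(OC)c1B1OC(C)(C)C(C)(C)O1)[C@@H](C)N(C)[C@@H](C)C2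
A2 | alternative 1 | 1-bromo-4,5-dimethoxy-7-methylnaphthalene | COc1ccc(Br)c2cc(C)cc(OC)c12
A3 | alternative 2 | (1R,3S)-1,2,3-trimethyl-1,2,3,4-tetrahydroisoquinoline-6,8-diol | Oc1cc2c(c(O)c1)[C@@H](C)N(C)[C@@H](C)C2
A4 | alternative 2 | 8-methoxy-6-methylnaphthalen-1-ol | COc1cc(C)cc2cccc(O)c12
A5 | alternative 2 | (1R,3S)-7-(4-hydroxy-5-methoxy-7-methylnaphthalen-1-yl)-1,2,3-trimethyl-1,2,3,4-tetrahydroisoquinoline-6,8-diol | Oc1cc2c(c(O)c1-c1ccc(O)c3c(OC)cc(C)cc13)[C@@H](C)N(C)[C@@H](C)C2
A6 | alternative 3 | (1R,3S)-7-(furan-2-yl)-6,8-dimethoxy-1,2,3-trimethyl-1,2,3,4-tetrahydroisoquinoline | COc1cc2c(c(OC)c1-c1ccco1)[C@@H](C)N(C)[C@@H](C)C2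
A7 | alternative 3 | (1R,3S)-6,8-dimethoxy-7-(5-methoxy-7-methyl-1,4-dihydro-1,4-epoxynaphthalen-1-yl)-1,2,3-trimethyl-1,2,3,4-tetrahydroisoquinoline | COc1cc(C)cc2c1C1OC2(C=C1)c1c(OC)cc2c(c1OC)[C@@H](C)N(C)[C@@H](C)C2
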